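4 questions hang on one curve, the target in a flask whose reagent charge is half that of the theta run.

- theta: starting material 0.050 M; reagent 0.20 M; catalyst 0.10 mM; run made earlier
- flask: starting material 0.050 M; reagent 0.100 M; catalyst 0.10 mM; time 30 h

theta run (percent of the starting material charged): time / h: target / % = 0.250: 12.8; 0.417: 19.5; 0.833: 30.4; 1.50: 38.1; 3.00: 39.0

(each reading ± 0.3 percentage points)



* when, up to 30 h, the flask holds most target
* the amount of target, in percent of the starting material charged, at that time
* earliest time at which at least nineteen twentieths of that best amount are there
* latest time at which they still are

Two chemists dispute what that cut does to the target. The first reads the sharp flattening as over-reaction of target with reagent, so making and loss scale together and the clock merely stretches. The theta run stands at one reagent level, so its readings leave the two views open. I hold the second view: I lay the loss on the catalyst, charged equally in both flasks, freeze the loss constant and let reagent move the making.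

The first reading of the theta run gives a pseudo-first-order making constant of 0.548 /h at 0.20 M of reagent, early loss neglected. The theta curve then reads flat, 38.1% to 39.0%, so near 2.25 h I set making equal to loss. With 38.5% target there, and the starting material decayed exponentially, the loss constant reads 0.414 /h.

The carried quantity is the balance level, 0.151 M: the reagent concentration at which the making constant equals the loss constant. The flask's reagent charge stands at 0.661 of it. For consecutive first-order steps, the peak fraction is that ratio raised to the power one over one minus the ratio, which gives 29.5% at 2.95 h. Taken one to one, the charges let the flask's reagent fall towards 50.0%, so I take that time as an early edge.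

The forecast, the first chemist's, says 40.5% at 5 h, with the window from 3.6 h to 8.6 h, on the ground that “the yield-versus-conversion curve does not depend on reagent level”.

The flask gives 29.7% at 3.71 h, and the window asked for runs from 2.34 h to 6.16 h.

    starting material + reagent ⇌ target (K = 120 /M, k = 3.10 /M/h)
    target + catalyst ⇌ isomer of the product A + catalyst, rate k2*[catalyst]*[target] forward; the back reaction follows from the equilibrium constant (k = 1100 /M/h)
    starting material + reagent ⇌ isomer of the product A (K = 29.0 /M, k = 1.10 /M/h)
    target + catalyst ⇌ isomer of the product B + catalyst, rate k4*[catalyst]*[target] forward; the back reaction follows from the equilibrium constant (K = 2.90, k = 3800 /M/h)

The flask's peak sits beside my 29.5% and comes later than 2.95 h, with reagent at 65.9% of its charge at 3.71 h. A neighbour flask, charged with 0.025 M of reagent and otherwise the same, has a charge at 0.165 of the balance level 0.151 M, and the same formula gives it 11.6%. Its simulated best is 11.5%, and at 30.0 h its reagent is down to 8.54% of its own charge.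

(The runs were generated by integration for substances that don't exist.)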